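If E comes back after each turnover while X is spent in it, the count to keep is how much D stands in the flask for each X charged. Here single-handed E works on the racemate of Z and J, with G also present.

| flask | Z | J | X | G | E | remark | time |
|---|---|---|---|---|---|---|---|
| delta | 0.020 M | 0.020 M | 0.80 equiv | 10 mM | 5.8 mol% | run made earlier |  |
| zeta | 0.020 M | 0.020 M | 0.80 equiv | 10 mM | 10 mol% | run made earlier |  |
| theta | 0.020 M | 0.020 M | 0.45 equiv | 10 mM | 5 mol% | run made earlier |  |
| Friday's | 0.020 M | 0.020 M | 0.800 equiv | 10.0 mM | 5 mol% |  | 50 min |
| Wednesday's | 0.020 M | 0.020 M | 0.260 equiv | 10.0 mM | 8 mol% |  | 50 min |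

- delta (time / min: D / %, Z / %): 6.00: 22.9, 26.3; 12.0: 28.3, 23.2; 20.0: 29.8, 20.3; 25.0: 30.3, 20.0
- zeta (time / min: D / %, Z / %): 2.00: 18.9, 30.3; 5.00: 26.0, 23.5; 10.0: 28.7, 20.9; 25.0: 29.9, 20.3
- theta (time / min: D / %, Z / %): 3.00: 9.9, 40.3; 8.00: 15.2, 35.3; 15.0: 16.7, 33.1; 25.0: 17.2, 33.4

(standard deviation of a reading: 0.5 percentage points)

- E is single-handed; Z and J are mirror images of each other, charged as a racemate, each of them at the stated concentration
- what was read earlier has a scatter of 0.5 percentage points, one standard deviation

* which of the two ends with the higher amount of D, in percent of the Z and J together charged ("neither" if they lie within 2 percentage points) (Friday's / Wednesday's / neither)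
* D at the end, in percent of the Z and J together charged, Friday's
* D at the end, in percent of the Z and J together charged, Wednesday's

Friday's looks nearly like delta: the same X, with E at 5 mol% against 5.8 mol%. Zeta shows that the loading hardly moves the end, since at 25.0 min delta reads 30.3% of D and zeta, with 10 mol% of E, reads 29.9%, a gap smaller than the scatter of 0.5 percentage points. Theta, with less X, stops lower, at 17.2%.

Z and J are charged equally, so one equivalent on Z counts 0.5 on the pair. Delta's X is then 0.400 of the charge and theta's 0.225. We divide the end fraction of D by that fraction of X:

delta: 30.3% / 0.400 = 0.757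
theta: 17.2% / 0.225 = 0.764

This ratio is the D share, and the two runs agree on it.

Loading times time serves as the clock. Delta had flattened at 1.45 min, while Friday's gets 2.50 min and Wednesday's 4.00 min. Both run longer on this clock, so we expect each to reach its end, and the D share gives our figures:

Friday's: 0.757 × 0.400 = 30.3%
Wednesday's: 0.757 × 0.130 = 9.85%

The forecast said Friday's ends higher, with 30% (29% to 31%) and 10.1% (9.2% to 11%), a Wednesday's figure slightly above ours, and held that “E only sets the speed”.

    X + G → Q (k = 0.806 /M/min)
    X + E + Z → E + D (k = 12000 /M²/min)
    X + E + J → E + L (k = 2730 /M²/min)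

Friday's ends higher, with 29.4% of D against 10.2% in Wednesday's, which is a D share of 0.735 and 0.787. In Friday's at 2.50 min, X has a half-life of 4.1 min by way of Z against 14 min by way of J and 88 min by way of G, and the rate of X's use by way of Z over that by way of J falls from 4.4 at the start to 3.4 there, while the selectivity factor, the ratio of the two rate constants, stays at 4.40. In the neighbour like Friday's but with 0.200 equiv of X, the carried 0.757 gives 7.57%, and that flask ends at 7.82%.

(Readings and results were generated by integration from invented constants; scatter was added.)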